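**Retrosynthetic overview**

- Feature: the ketone carbon lies between aromatic C8 of ring A (flanked by C7–O and by C8a–O1) and alkene carbon Cα, so an aryl iodide at C8, CO and an (E)-styrylboron reagent map onto C8–C(=O)–Cα.
- Target 15 ⇐ tetra-MOM enone 14 (acidic deprotection) ⇐ C8 iodide 9 + CO 13 + styrylboronate 12, with both bonds to the carbonyl carbon made in one palladium-catalysed step.
- Iodide 9 ⇐ NIS iodination of tris-MOM chroman 8 ⇐ (S)-chromanetriol 7 ⇐ acid-promoted 6-endo opening of (S)-epoxide 6 ⇐ Shi epoxidation of silylated 2-prenylphloroglucinol 4 ⇐ phloroglucinol 1 + prenyl bromide 2.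
- Boronate 12 ⇐ boron–Wittig olefination of 4-(methoxymethoxy)benzaldehyde 11 ⇐ 4-hydroxybenzaldehyde 10.
- Ring order: both benzene rings are bought; dihydropyran ring B is the only ring formed (step 4), before the coupling.

Key step: step 9

Remark on the chemistry: the phenols are carried through the epoxidation as TBS ethers because these tolerate its basic aqueous medium, and the L-fructose-derived enantiomer of the Shi ketone is assumed to be available.

**Route**

Step 1
Reactants: 1 phloroglucinol; 2 prenyl bromide
Product: 3 2-(3-methylbut-2-en-1-yl)benzene-1,3,5-triol (2-prenylphloroglucinol)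
Conditions: DBU, THF, 0 °C → rt, 1 in excess
Reagents that add atoms: none
Why: C-allylation of the ambident phloroglucinol anion by the soft primary allylic bromide (SN2); the three ring positions of 1 are equivalent and the excess of 1 should hold back di-prenylation.

Step 2
Reactants: 3 2-prenylphloroglucinol
Product: 4 2-(3-methylbut-2-en-1-yl)-1,3,5-tris(tert-butyldimethylsilyloxy)benzene
Conditions: TBSCl, imidazole, DMF, rt
Reagents that add atoms: tert-butyldimethylsilyl chloride, CC(C)(C)[Si](C)(C)Cl
Why: Imidazole-mediated O-silylation of the three phenols, which masks the oxidation-prone triol as ethers that are inert to dioxiranes and to the basic epoxidation medium.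

Step 3
Reactants: 4 tris-TBS prenylarene
Product: 5 (S)-3-[2,4,6-tris(tert-butyldimethylsilyloxy)benzyl]-2,2-dimethyloxirane
Conditions: L-fructose-derived Shi ketone (30 mol%), KHSO5 (as 2KHSO5·KHSO4·K2SO4), K2CO3, Bu4NHSO4, aq. Na2B4O7 buffer, MeCN/CH2(OMe)2, 0 °C
Reagents that add atoms: potassium peroxymonosulfate KHSO5, [K+].[O-]S(=O)(=O)OO
Why: Shi asymmetric epoxidation of a trisubstituted alkene by the chiral dioxirane through a spiro transition state; the D-fructose-derived ketone gives the R epoxide with 2-methylalk-2-enes, so its enantiomer should set the S centre by reagent control.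

Step 4
Reactants: 5 (S)-epoxide tris-TBS ether
Product: 7 (S)-2,2-dimethylchromane-3,5,7-triol, via triol epoxide 6 (not isolated)
Conditions: TBAF/AcOH (1:1), THF, 0 °C; aqueous work-up; then CSA (cat.), CH2Cl2/THF, 0 °C
Reagents that add atoms: none
Why: Buffered fluoride desilylation frees the phenols without forming phenoxides, and the acid-catalysed 6-endo (Markovnikov) opening of the epoxide at its tertiary carbon by either of the two equivalent ortho hydroxyls then closes ring B; no bond at the stereocentre is broken, so S is retained.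

Step 5
Reactants: 7 (S)-2,2-dimethylchromane-3,5,7-triol
Product: 8 (S)-3,5,7-tris(methoxymethoxy)-2,2-dimethylchromane
Conditions: NaH, MOMCl, DMF, 0 °C → rt
Reagents that add atoms: chloromethyl methyl ether, COCCl
Why: Williamson-type O-alkylation of the two phenoxides and the secondary alkoxide by the hard electrophile MOMCl, giving acetals that are stable to NIS and to the basic coupling.

Step 6
Reactants: 8 tris-MOM chroman
Product: 9 (S)-8-iodo-3,5,7-tris(methoxymethoxy)-2,2-dimethylchromane
Conditions: NIS (1.0 equiv), DMF, −20 → 0 °C, dark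
Reagents that add atoms: N-iodosuccinimide, O=C1CCC(=O)N1I
Why: Electrophilic aromatic iodination (SEAr) of the trialkoxy-activated ring A; as in 5,7-dialkoxyflavans, attack should go to C8 next to the tied-back ring oxygen O1 and not to C6, which is screened by the C5 MOM group that the C4 methylene turns toward it, while one equivalent of acid-free NIS at low temperature holds back the diiodide and spares the acetals.

Step 7
Reactants: 10 4-hydroxybenzaldehyde
Product: 11 4-(methoxymethoxy)benzaldehyde
Conditions: MOMCl, i-Pr2NEt, CH2Cl2, 0 °C → rt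
Reagents that add atoms: chloromethyl methyl ether, COCCl
Why: O-alkylation of the acidic para-formyl phenol under amine base, so that no free phenol can intercept the aroyl–palladium intermediate later.

Step 8
Reactants: 11 4-(methoxymethoxy)benzaldehyde
Product: 12 (E)-2-[4-(methoxymethoxy)styryl]-4,4,5,5-tetramethyl-1,3,2-dioxaborolane
Conditions: CH2(Bpin)2, LiTMP (lithium 2,2,6,6-tetramethylpiperidide), THF, 0 °C; then 11, −78 °C → rt
Reagents that add atoms: bis[(pinacolato)boryl]methane, CC1(C)OB(CB2OC(C)(C)C(C)(C)O2)OC1(C)C
Why: Boron–Wittig olefination, in which the α-boryl carbanion adds to the aldehyde and syn elimination of the boron–oxygen pair gives the trans alkenylboronate in one step.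

Step 9
Reactants: 9 (S)-8-iodo-3,5,7-tris(methoxymethoxy)-2,2-dimethylchromane; 13 carbon monoxide; 12 (E)-styrylboronate
Product: 14 (S,E)-3-[4-(methoxymethoxy)phenyl]-1-[3,5,7-tris(methoxymethoxy)-2,2-dimethylchroman-8-yl]prop-2-en-1-one
Conditions: PdCl2(dppf) (5 mol%), K2CO3 (3 equiv), CO (5 bar), anisole/H2O (20:1), 80 °C
Reagents that add atoms: none
Why: Zerovalent palladium formed from PdCl2(dppf) inserts into the C8–I bond, CO inserts to give an aroyl complex of divalent palladium, the base-activated alkenylboronate 12 transmetalates with retention of the E geometry, and reductive elimination releases the enone and returns zerovalent palladium. The closest known reaction type is the carbonylative Suzuki–Miyaura coupling of aryl iodides with organoboron reagents to unsymmetrical ketones, used here with an alkenylboronate so that the C8–C(=O) and C(=O)–Cα bonds form in one operation. No ring is closed and no stereocentre is created; the remote C3 centre is not touched. The step needs CO insertion to run ahead of direct transmetalation, and the substrate secures this because the aryl–palladium centre at C8 is flanked by the C7 MOM ether and by O1 on C8a, so transmetalation at the aryl stage is slow while CO insertion under pressure stays fast. The bidentate dppf ligand holds the aroyl and alkenyl groups cis for quick reductive elimination, which limits decarbonylation and alkene isomerisation.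

Step 10
Reactants: 14 tetra-MOM enone
Product: 15 (S,E)-3-(4-hydroxyphenyl)-1-(3,5,7-trihydroxy-2,2-dimethylchroman-8-yl)prop-2-en-1-one (target)
Conditions: 3 M aq. HCl, MeOH/THF, rt → 40 °C
Reagents that add atoms: none
Why: Acid-catalysed acetal cleavage (transacetalisation to methanol) removes the three aryl MOM ethers and then the secondary alkyl one; the chroman ether, the E-enone and the C3 centre should tolerate dilute acid, and mild temperature with a short reaction time should hold back closure of the ortho-hydroxy enone to a flavanone.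

**Compound list**

1 | phloroglucinol | Oc1cc(O)cc(O)c1 | starting material
2 | prenyl bromide | CC(C)=CCBr | starting material
3 | 2-(3-methylbut-2-en-1-yl)benzene-1,3,5-triol | CC(C)=CCc1c(O)cc(O)cc1O | intermediate
4 | 2-(3-methylbut-2-en-1-yl)-1,3,5-tris(tert-butyldimethylsilyloxy)benzene | CC(C)=CCc1c(O[Si](C)(C)C(C)(C)C)cc(O[Si](C)(C)C(C)(C)C)cc1O[Si](C)(C)C(C)(C)C | intermediate
5 | (S)-3-[2,4,6-tris(tert-butyldimethylsilyloxy)benzyl]-2,2-dimethyloxirane | CC1(C)O[C@H]1Cc1c(O[Si](C)(C)C(C)(C)C)cc(O[Si](C)(C)C(C)(C)C)cc1O[Si](C)(C)C(C)(C)C | intermediate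
6 | (S)-2-[(3,3-dimethyloxiran-2-yl)methyl]benzene-1,3,5-triol (triol epoxide) | CC1(C)O[C@H]1Cc1c(O)cc(O)cc1O | intermediate (not isolated)
7 | (S)-2,2-dimethylchromane-3,5,7-triol | CC1(C)Oc2cc(O)cc(O)c2C[C@@H]1O | intermediate
8 | (S)-3,5,7-tris(methoxymethoxy)-2,2-dimethylchromane | CC1(C)Oc2cc(OCOC)cc(OCOC)c2C[C@@H]1OCOC | intermediate
9 | (S)-8-iodo-3,5,7-tris(methoxymethoxy)-2,2-dimethylchromane | CC1(C)Oc2c(I)c(OCOC)cc(OCOC)c2C[C@@H]1OCOC | intermediate
10 | 4-hydroxybenzaldehyde | O=Cc1ccc(O)cc1 | starting material
11 | 4-(methoxymethoxy)benzaldehyde | COCOc1ccc(C=O)cc1 | intermediate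
12 | (E)-2-[4-(methoxymethoxy)styryl]-4,4,5,5-tetramethyl-1,3,2-dioxaborolane | COCOc1ccc(/C=C/B2OC(C)(C)C(C)(C)O2)cc1 | intermediate
13 | carbon monoxide | [C-]#[O+] | starting material
14 | (S,E)-3-[4-(methoxymethoxy)phenyl]-1-[3,5,7-tris(methoxymethoxy)-2,2-dimethylchroman-8-yl]prop-2-en-1-one | CC1(C)Oc2c(C(=O)/C=C/c3ccc(OCOC)cc3)c(OCOC)cc(OCOC)c2C[C@@H]1OCOC | intermediate
15 | (S,E)-3-(4-hydroxyphenyl)-1-(3,5,7-trihydroxy-2,2-dimethylchroman-8-yl)prop-2-en-1-one | CC1(C)Oc2c(c(O)cc(O)c2C(=O)/C=C/c2ccc(O)cc2)C[C@@H]1O | target

**Step count**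

Total: 10 steps. Longest linear sequence: 8 steps (steps 1–6, 9, 10); the boronate branch (steps 7–8) joins at step 9.

**Steps most likely to fail**

Step 9. Transmetalation onto the hindered, electron-rich aroyl–palladium species may be slow, so that loss of iodine by reduction, hydroxycarbonylation to the benzoic acid or coupling without CO could take over. Fallback (stepwise acylation in place of the three-component coupling): aldehyde 11 is converted by Horner–Wadsworth–Emmons olefination with diethyl [2-(methoxy(methyl)amino)-2-oxoethyl]phosphonate and NaH in THF into the Weinreb amide (E)-N-methoxy-N-methyl-3-[4-(methoxymethoxy)phenyl]prop-2-enamide F1. Iodide 9 is submitted to iodine–lithium exchange (n-BuLi, THF, −78 °C) to give (S)-8-lithio-3,5,7-tris(methoxymethoxy)-2,2-dimethylchromane F2, which is added to F1. Collapse of the chelated adduct on work-up should give enone 14, where the route is rejoined.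

Step 6. The iodination may not discriminate well enough between C6 and C8, or may run on to the diiodide. Fallback (the selection is moved from the electrophilic step to a metal–halogen exchange): chroman 8 is iodinated exhaustively (NIS in excess, DMF, rt) to (S)-6,8-diiodo-3,5,7-tris(methoxymethoxy)-2,2-dimethylchromane F3. One equivalent of i-PrMgCl·LiCl (THF, −40 °C) is then expected to exchange the C6 iodine, whose aryl–magnesium bond is chelated by both flanking MOM acetals, giving (S)-[8-iodo-3,5,7-tris(methoxymethoxy)-2,2-dimethylchroman-6-yl]magnesium chloride F4. Protonation with MeOH returns to iodide 9.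

Step 4. After desilylation the phenol may open the epoxide in the 5-exo mode at the secondary carbon, giving a dihydrobenzofuran with inversion, or the free phloroglucinol epoxide may decompose before ring closure. Fallback (ring B is closed before the stereocentre is set, so the ring-size question cannot arise): triol 3 is cyclised oxidatively with DDQ (dioxane, heat) to 2,2-dimethyl-2H-chromene-5,7-diol F5, which is protected (MOMCl, i-Pr2NEt, CH2Cl2) as 5,7-bis(methoxymethoxy)-2,2-dimethyl-2H-chromene F6. Jacobsen epoxidation with (S,S)-[N,N′-bis(3,5-di-tert-butylsalicylidene)-1,2-cyclohexanediaminato]MnCl, aq. NaOCl and 4-phenylpyridine N-oxide in CH2Cl2 at 0 °C should give (3S,4S)-3,4-epoxy-5,7-bis(methoxymethoxy)-2,2-dimethylchromane F7. Hydride opening at the benzylic C4 (LiAlH4, THF, 0 °C) should give (S)-5,7-bis(methoxymethoxy)-2,2-dimethylchroman-3-ol F8, and MOM protection of the 3-hydroxyl (NaH, MOMCl) returns to chroman 8.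

**Further compounds**

F1 | step 9 | (E)-N-methoxy-N-methyl-3-[4-(methoxymethoxy)phenyl]prop-2-enamide | COCOc1ccc(/C=C/C(=O)N(C)OC)cc1
F2 | step 9 | (S)-8-lithio-3,5,7-tris(methoxymethoxy)-2,2-dimethylchromane | CC1(C)Oc2c([Li])c(OCOC)cc(OCOC)c2C[C@@H]1OCOC
F3 | step 6 | (S)-6,8-diiodo-3,5,7-tris(methoxymethoxy)-2,2-dimethylchromane | CC1(C)Oc2c(I)c(OCOC)c(I)c(OCOC)c2C[C@@H]1OCOC
F4 | step 6 | (S)-[8-iodo-3,5,7-tris(methoxymethoxy)-2,2-dimethylchroman-6-yl]magnesium chloride | CC1(C)Oc2c(I)c(OCOC)c([Mg]Cl)c(OCOC)c2C[C@@H]1OCOC
F5 | step 4 | 2,2-dimethyl-2H-chromene-5,7-diol | CC1(C)C=Cc2c(O)cc(O)cc2O1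
F6 | step 4 | 5,7-bis(methoxymethoxy)-2,2-dimethyl-2H-chromene | CC1(C)C=Cc2c(OCOC)cc(OCOC)cc2O1
F7 | step 4 | (3S,4S)-3,4-epoxy-5,7-bis(methoxymethoxy)-2,2-dimethylchromane | CC1(C)Oc2cc(OCOC)cc(OCOC)c2[C@@H]2O[C@H]12
F8 | step 4 | (S)-5,7-bis(methoxymethoxy)-2,2-dimethylchroman-3-ol | CC1(C)Oc2cc(OCOC)cc(OCOC)c2C[C@@H]1O
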